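## Retrosynthetic overview

- Ring B (the 2H-pyran-2-one) is built first and carried as its tert-butyl ester; ring A (the butyrolactone, O1–C2(=O)–C3–C4–C5) is closed in the penultimate step, and acidolysis of the ester ends the route.
- Enabling feature: in ring A the O1–C2(=O) unit bridges C5 and C3, which are 1,3-related through C4, and C3 bears the CH2 bonded to C-4 of ring B. C5 can therefore be a primary bromide, and C3 the far carbon of an (E)-alkene conjugated to ring B, a polarised radical acceptor.
- Key disconnection: O1–C5 and C2–C3 in one flask. Oxalate supplies O1–C2(=O), first by O-alkylation at C5, then by oxidative decarboxylation to an alkoxycarbonyl radical that closes 5-exo on C3, trans to the C4 benzyl group.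
- The acyclic precursor comes from Suzuki coupling of a pyranone triflate (dioxinone plus oxalate diester, thermolysis, triflation) with an (E)-alkenyl boronate made by cross-metathesis of a homoallylic bromide.
- The C4 stereocentre is set by Evans deconjugative alkylation of a crotonyl imide with 3,4-dimethoxybenzyl bromide, followed by reduction and bromination.

Key step: step 10

Remark: all seven starting materials are taken as commercial, and ring A is numbered O1, C2 (carbonyl), C3, C4, C5 throughout.

## Route

Step 1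
Reactants: 1 (R)-4-benzyloxazolidin-2-one; 2 (E)-but-2-enoyl chloride
Product: 3 (R)-4-benzyl-3-[(E)-but-2-enoyl]oxazolidin-2-one
Conditions: n-BuLi, THF, −78 °C; then 2, −78 to 0 °C
Reagents that add atoms: none
Why: N-acylation of the lithiated oxazolidinone (attachment of the Evans auxiliary) is routine and leaves the (E)-crotonyl unit intact at low temperature.

Step 2
Reactants: 3 (R)-4-benzyl-3-[(E)-but-2-enoyl]oxazolidin-2-one; 4 4-(bromomethyl)-1,2-dimethoxybenzene
Product: 5 (R)-4-benzyl-3-[(R)-2-(3,4-dimethoxybenzyl)but-3-enoyl]oxazolidin-2-one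
Conditions: NaN(SiMe3)2, THF, −78 °C; then 4
Reagents that add atoms: none
Why: Evans deconjugative alkylation: γ-deprotonation gives the chelated (Z)-dienolate, which is alkylated at the α-carbon on the face opposite the auxiliary benzyl group, so the (R) auxiliary should set the (R) centre that becomes C4.

Step 3
Reactants: 5 (R)-4-benzyl-3-[(R)-2-(3,4-dimethoxybenzyl)but-3-enoyl]oxazolidin-2-one
Product: 6 (R)-2-(3,4-dimethoxybenzyl)but-3-en-1-ol
Conditions: LiBH4, MeOH, THF, 0 °C; aq. NH4Cl
Reagents that add atoms: none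
Why: Reductive cleavage of the imide with LiBH4 should give the primary alcohol without touching the β,γ-alkene or the stereocentre, and returns the auxiliary.

Step 4
Reactants: 6 (R)-2-(3,4-dimethoxybenzyl)but-3-en-1-ol
Product: 7 (R)-4-[2-(bromomethyl)but-3-en-1-yl]-1,2-dimethoxybenzene
Conditions: CBr4, PPh3, CH2Cl2, 0 °C
Reagents that add atoms: carbon tetrabromide, BrC(Br)(Br)Br
Why: The Appel reaction converts the primary alcohol into the bromide by SN2 at the CH2 carbon, which does not involve the stereocentre.

Step 5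
Reactants: 7 (R)-4-[2-(bromomethyl)but-3-en-1-yl]-1,2-dimethoxybenzene; 8 4,4,5,5-tetramethyl-2-vinyl-1,3,2-dioxaborolane
Product: 9 2-[(R,E)-3-(bromomethyl)-4-(3,4-dimethoxyphenyl)but-1-en-1-yl]-4,4,5,5-tetramethyl-1,3,2-dioxaborolane
Conditions: 8 (3 equiv), second-generation Grubbs catalyst (5 mol %), 1,4-benzoquinone (10 mol %), CH2Cl2, 40 °C
Reagents that add atoms: none
Why: Olefin cross-metathesis of the terminal alkene with the vinyl boronate is expected to give the (E)-alkenyl boronate because of the bulky boryl group, with benzoquinone suppressing ruthenium hydride alkene migration that would endanger the allylic centre.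

Step 6
Reactants: 10 2,2,6-trimethyl-4H-1,3-dioxin-4-one; 11 di-tert-butyl oxalate
Product: 12 tert-butyl 3-(2,2-dimethyl-4-oxo-4H-1,3-dioxin-6-yl)-2-oxopropanoate
Conditions: LiN(iPr)2, THF, −78 °C (10 in twofold amount); then 11; AcOH
Reagents that add atoms: none
Why: Claisen-type γ-acylation of the dioxinone lithium dienolate by the highly electrophilic oxalate diester, with the acidic product protected as its enolate by the second equivalent of dienolate.

Step 7
Reactants: 12 tert-butyl 3-(2,2-dimethyl-4-oxo-4H-1,3-dioxin-6-yl)-2-oxopropanoate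
Product: 14 tert-butyl 4-hydroxy-2-oxo-2H-pyran-6-carboxylate, via acylketene 13 (not isolated)
Conditions: toluene, 110 °C
Reagents that add atoms: none
Why: Thermal retro-(4+2) loss of acetone gives the acylketene, which is trapped by the enol oxygen of the α-keto ester in a six-membered lactonisation to the aromatic 4-hydroxy-2-pyranone (ring B).

Step 8
Reactants: 14 tert-butyl 4-hydroxy-2-oxo-2H-pyran-6-carboxylate
Product: 15 tert-butyl 2-oxo-4-(trifluoromethanesulfonyloxy)-2H-pyran-6-carboxylate
Conditions: Tf2O, Et3N, CH2Cl2, −78 °C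
Reagents that add atoms: trifluoromethanesulfonic anhydride, O=S(=O)(OS(=O)(=O)C(F)(F)F)C(F)(F)F
Why: O-sulfonylation of the acidic vinylogous carboxylic acid OH gives the pyranone triflate, an activated partner for cross-coupling.

Step 9
Reactants: 9 2-[(R,E)-3-(bromomethyl)-4-(3,4-dimethoxyphenyl)but-1-en-1-yl]-4,4,5,5-tetramethyl-1,3,2-dioxaborolane; 15 tert-butyl 2-oxo-4-(trifluoromethanesulfonyloxy)-2H-pyran-6-carboxylate
Product: 16 tert-butyl 4-[(R,E)-3-(bromomethyl)-4-(3,4-dimethoxyphenyl)but-1-en-1-yl]-2-oxo-2H-pyran-6-carboxylate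
Conditions: Pd(dppf)Cl2 (5 mol %), K3PO4, THF/H2O, 40 °C
Reagents that add atoms: none
Why: Suzuki–Miyaura coupling: the vinylogous acyl triflate adds quickly to zerovalent palladium, the alkenyl boronate transfers with retention of (E) geometry, and the unactivated primary alkyl bromide should not react under these conditions.

Step 10
Reactants: 16 tert-butyl 4-[(R,E)-3-(bromomethyl)-4-(3,4-dimethoxyphenyl)but-1-en-1-yl]-2-oxo-2H-pyran-6-carboxylate; 17 dicesium oxalate
Product: 19 tert-butyl 4-{[(3R,4R)-4-(3,4-dimethoxybenzyl)-2-oxotetrahydrofuran-3-yl]methyl}-2-oxo-2H-pyran-6-carboxylate, via cesium half-oxalate 18 (not isolated)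
Conditions: Cs2C2O4 (1.1 equiv), DMSO, 50 °C, dark; then Ir[dF(CF3)ppy]2(dtbbpy)PF6 (1 mol %), H2O, DME, 450 nm LED, 25 °C, same flask
Reagents that add atoms: none
Why: Proposed new method: the oxalate dianion should displace the primary bromide of 16 (SN2 at C5, forming O1–C5) to give half-oxalate 18, whose carboxylate is then oxidised by the excited trivalent iridium photocatalyst and loses CO2 to an alkoxycarbonyl radical; this radical closes ring A by 5-exo-trig attack of its carbonyl carbon on C3 (the δ-carbon of the dienyl lactone of ring B), forming C2–C3, and the pyranone-stabilised radical so formed is reduced by divalent iridium and protonated by water. The closest known reaction types are the photoredox oxidation of cesium alkyl oxalates to alkoxycarbonyl radicals that cyclise 5-exo onto alkenes, and the tin hydride cyclisation of Se-phenyl selenocarbonates to butyrolactones; not yet shown are the making of the oxalate by O-alkylation in the same flask and an alkenylpyranone as the acceptor. Ring A closes in the 5-exo-trig radical mode after the intermolecular SN2 step has tied O1 to C5. The new stereocentre C3 is controlled by the existing C4 centre: in the chair-like transition state the 3,4-dimethoxybenzyl group lies pseudo-equatorial, which places the pyranylmethyl arm trans to it (3R,4R). The step needs mono-O-alkylation of oxalate without loss of HBr, 5-exo instead of 6-endo closure, and oxidation of the carboxylate instead of the dimethoxyarene; these are served by the low nucleophilicity and basicity of the half-oxalate, by the polarised acceptor that places the new radical next to ring B, and by the irreversible decarboxylation that drains the oxalate radical.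

Step 11
Reactants: 19 tert-butyl 4-{[(3R,4R)-4-(3,4-dimethoxybenzyl)-2-oxotetrahydrofuran-3-yl]methyl}-2-oxo-2H-pyran-6-carboxylate
Product: 20 4-{[(3R,4R)-4-(3,4-dimethoxybenzyl)-2-oxotetrahydrofuran-3-yl]methyl}-2-oxo-2H-pyran-6-carboxylic acid
Conditions: TFA, CH2Cl2, 0 °C to rt
Reagents that add atoms: none
Why: Acidolysis of the tert-butyl ester (loss of the tert-butyl cation as isobutene) should free the acid without affecting the lactone, the pyranone, the methyl ethers or the two stereocentres.

## Compound list

1 | (R)-4-benzyloxazolidin-2-one | O=C1N[C@H](Cc2ccccc2)CO1 | starting material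
2 | (E)-but-2-enoyl chloride | C/C=C/C(=O)Cl | starting material
3 | (R)-4-benzyl-3-[(E)-but-2-enoyl]oxazolidin-2-one | C/C=C/C(=O)N1[C@H](Cc2ccccc2)COC1=O | intermediate
4 | 4-(bromomethyl)-1,2-dimethoxybenzene | COc1ccc(CBr)cc1OC | starting material
5 | (R)-4-benzyl-3-[(R)-2-(3,4-dimethoxybenzyl)but-3-enoyl]oxazolidin-2-one | C=C[C@@H](Cc1ccc(OC)c(OC)c1)C(=O)N1[C@H](Cc2ccccc2)COC1=O | intermediate
6 | (R)-2-(3,4-dimethoxybenzyl)but-3-en-1-ol | C=C[C@@H](Cc1ccc(OC)c(OC)c1)CO | intermediate
7 | (R)-4-[2-(bromomethyl)but-3-en-1-yl]-1,2-dimethoxybenzene | C=C[C@@H](Cc1ccc(OC)c(OC)c1)CBr | intermediate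
8 | 4,4,5,5-tetramethyl-2-vinyl-1,3,2-dioxaborolane | C=CB1OC(C)(C)C(C)(C)O1 | starting material
9 | 2-[(R,E)-3-(bromomethyl)-4-(3,4-dimethoxyphenyl)but-1-en-1-yl]-4,4,5,5-tetramethyl-1,3,2-dioxaborolane | BrC[C@H](Cc1ccc(OC)c(OC)c1)/C=C/B1OC(C)(C)C(C)(C)O1 | intermediate
10 | 2,2,6-trimethyl-4H-1,3-dioxin-4-one | CC1=CC(=O)OC(C)(C)O1 | starting material
11 | di-tert-butyl oxalate | CC(C)(C)OC(=O)C(=O)OC(C)(C)C | starting material
12 | tert-butyl 3-(2,2-dimethyl-4-oxo-4H-1,3-dioxin-6-yl)-2-oxopropanoate | CC1(C)OC(CC(=O)C(=O)OC(C)(C)C)=CC(=O)O1 | intermediate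
13 | tert-butyl 2,4,6-trioxohex-5-enoate (acylketene, not isolated) | O=C=CC(=O)CC(=O)C(=O)OC(C)(C)C | intermediate
14 | tert-butyl 4-hydroxy-2-oxo-2H-pyran-6-carboxylate | CC(C)(C)OC(=O)c1cc(O)cc(=O)o1 | intermediate
15 | tert-butyl 2-oxo-4-(trifluoromethanesulfonyloxy)-2H-pyran-6-carboxylate | CC(C)(C)OC(=O)c1cc(OS(=O)(=O)C(F)(F)F)cc(=O)o1 | intermediate
16 | tert-butyl 4-[(R,E)-3-(bromomethyl)-4-(3,4-dimethoxyphenyl)but-1-en-1-yl]-2-oxo-2H-pyran-6-carboxylate | BrC[C@H](Cc1ccc(OC)c(OC)c1)/C=C/c1cc(C(=O)OC(C)(C)C)oc(=O)c1 | intermediate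
17 | dicesium oxalate | [Cs+].[Cs+].[O-]C(=O)C([O-])=O | starting material
18 | cesium 2-{[(R,E)-4-[6-(tert-butoxycarbonyl)-2-oxo-2H-pyran-4-yl]-2-(3,4-dimethoxybenzyl)but-3-en-1-yl]oxy}-2-oxoacetate (half-oxalate, not isolated) | [Cs+].[O-]C(=O)C(=O)OC[C@H](Cc1ccc(OC)c(OC)c1)/C=C/c1cc(C(=O)OC(C)(C)C)oc(=O)c1 | intermediate
19 | tert-butyl 4-{[(3R,4R)-4-(3,4-dimethoxybenzyl)-2-oxotetrahydrofuran-3-yl]methyl}-2-oxo-2H-pyran-6-carboxylate | COc1ccc(C[C@H]2COC(=O)[C@@H]2Cc2cc(C(=O)OC(C)(C)C)oc(=O)c2)cc1OC | intermediate
20 | 4-{[(3R,4R)-4-(3,4-dimethoxybenzyl)-2-oxotetrahydrofuran-3-yl]methyl}-2-oxo-2H-pyran-6-carboxylic acid | COc1ccc(C[C@H]2COC(=O)[C@@H]2Cc2cc(C(=O)O)oc(=O)c2)cc1OC | target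

## Step count and risks

Total step count: 11. Longest linear sequence: 8 (steps 1, 2, 3, 4, 5, 9, 10, 11); steps 6 to 8 form the three-step branch to triflate 15.

Steps most likely to fail:

Step 10. Several processes could defeat it:
- base-induced loss of HBr, or epimerisation of the allylic C4–H (the ε-hydrogen of the dienyl lactone), during the O-alkylation;
- unproductive quenching of the excited photocatalyst by the dimethoxyarene;
- sensitised (E)/(Z) isomerisation or dimerisation of the alkenylpyranone;
- insufficient trans selectivity in the radical ring closure.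

The fallback uses known polar chemistry, sets out from 7 (with 15) and comes back at 19. Hydroboration and oxidation of 7 (9-BBN, THF; then NaBO3) would give (R)-3-(bromomethyl)-4-(3,4-dimethoxyphenyl)butan-1-ol F1. Oxidation with TEMPO and PhI(OAc)2 in MeCN/H2O would give (R)-3-(bromomethyl)-4-(3,4-dimethoxyphenyl)butanoic acid F2. K2CO3 in DMF would close this by carboxylate SN2 at C5 to (R)-4-(3,4-dimethoxybenzyl)dihydrofuran-2(3H)-one F3. In parallel, 15 would be methylated (trimethylboroxine, Pd(dppf)Cl2, K2CO3, dioxane) to tert-butyl 4-methyl-2-oxo-2H-pyran-6-carboxylate F4 and brominated (NBS, AIBN, PhCF3, 80 °C) to tert-butyl 4-(bromomethyl)-2-oxo-2H-pyran-6-carboxylate F5. The lithium enolate of F3 (LiN(SiMe3)2, THF, −78 °C) would then be alkylated by F5 anti to the C4 substituent, which should give the trans lactone 19.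

Step 9. The vinylogous acyl triflate may hydrolyse under aqueous base, and the coupled product may lose HBr by base-induced elimination. The fallback avoids base, sets out from 15 and 7 and comes back at 16. Stille vinylation of 15 (tributyl(vinyl)stannane, Pd(PPh3)4, dioxane) would give tert-butyl 2-oxo-4-vinyl-2H-pyran-6-carboxylate F6, and cross-metathesis of F6 with 7 (second-generation Hoveyda–Grubbs catalyst, CH2Cl2, 40 °C) would give 16 directly.

Step 5. Metathesis of the α-branched alkene may be slow, with alkene migration through ruthenium hydrides (loss of the allylic stereocentre) and homodimerisation competing. The fallback sets out from 7 and comes back at 16, skipping boronate 9: a Heck reaction of 7 with triflate 15 under ligand-free conditions (Pd(OAc)2, Bu4NCl, NaHCO3, DMF, 60 °C). It makes no new compound (F0).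

## Further compounds

F1 | step 10 | (R)-3-(bromomethyl)-4-(3,4-dimethoxyphenyl)butan-1-ol | OCC[C@@H](Cc1ccc(OC)c(OC)c1)CBr
F2 | step 10 | (R)-3-(bromomethyl)-4-(3,4-dimethoxyphenyl)butanoic acid | OC(=O)C[C@@H](Cc1ccc(OC)c(OC)c1)CBr
F3 | step 10 | (R)-4-(3,4-dimethoxybenzyl)dihydrofuran-2(3H)-one | COc1ccc(C[C@H]2COC(=O)C2)cc1OC
F4 | step 10 | tert-butyl 4-methyl-2-oxo-2H-pyran-6-carboxylate | Cc1cc(C(=O)OC(C)(C)C)oc(=O)c1
F5 | step 10 | tert-butyl 4-(bromomethyl)-2-oxo-2H-pyran-6-carboxylate | BrCc1cc(C(=O)OC(C)(C)C)oc(=O)c1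
F6 | step 9 | tert-butyl 2-oxo-4-vinyl-2H-pyran-6-carboxylate | C=Cc1cc(C(=O)OC(C)(C)C)oc(=O)c1
F0 | step 5 | none | none
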